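| setting | alpha | dawn | dusk |
|---|---|---|---|
| starting material | 0.0050 M (fed, over 2.0 s) | 0.0050 M (fed, over 2.0 s) | 0.0050 M (fed, over 2.0 s) |
| partner | 0.71 equiv | 1.30 equiv | 2.00 equiv |
| remark | run made earlier |  |  |
| time |  | 3.0 min | 3.0 min |

alpha run (percent of the starting material charged)

| time / min | target / % | side product / % | starting material / % | isomer of the product / % |
|---|---|---|---|---|
| 0.250 | 39.0 | 1.9 | 2.6 | 13.7 |
| 0.500 | 43.5 | 2.3 | 1.1 | 13.8 |
| 1.33 | 45.1 | 2.9 | 0.3 | 13.7 |
| 3.00 | 47.0 | 3.9 | 0 | 14.1 |

(scatter of a reading: 0.3 percentage points)

- in percentages every species weighs as the starting material in it: one side product counts as two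
- reactions considered so far: starting material + partner -> isomer of the product; starting material <-> tautomer; starting material <-> dormant form; tautomer -> decomposed reagent; starting material + target -> side product; partner + tautomer -> target
- a reading of starting material is of its free form alone

* which of these there is most of at the end, counted by the starting material in it, dawn (side product / target / starting material / isomer of the product)
* which of these there is most of at the end, counted by the starting material in it, dusk (side product / target / starting material / isomer of the product)
* how much there is at the end of the one of these that leads, in percent of the starting material charged: dawn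
* how much there is at the end of the one of these that leads, in percent of the starting material charged: dusk

One run at one charge cannot show how a lead moves with partner, for a single ratio has no slope. Alpha can show it if read as two competitions.

What competes? Starting material either meets partner and becomes isomer of the product, or turns to tautomer. Partner then catches tautomer as target, or tautomer is lost. I book side product and any dormant form with those losses.

How much partner did alpha see? Target and isomer each took one partner, and so did side product, whose percentage counts two and so carries 0.5 of a partner per point, so partner fell from 0.71 equiv to 0.0795 equiv by 3.00 min, a mean of 0.395 equiv.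

Your rule? The slope, isomer over all else per equivalent of mean partner, is 0.416 per equiv. Target equals losses at a mean partner of 0.327 equiv, and target over losses grows in proportion to mean partner. Joining the two, isomer per target, a selectivity factor, equals the slope times the sum of mean partner and that level. With scarce partner it tends to 0.136; with abundant partner it climbs with partner.

The weak spot? Isomer already stood at 13.7% at 0.250 min, and partner's midpoint over that stretch is 0.442 equiv, above my mean, so my slope and isomer lean high.

Your call? Taking one equivalent as used, mean partner is the charge less 0.5. Dawn, at 0.800 equiv, gives a ratio of 0.469 and target 53.3%. Dusk, at 1.50 equiv, gives 0.760, which is below one: target 50.6%, isomer 38.4%.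

The forecast names target at 48% for dawn, and isomer of the product at 42% for dusk: "This is a close call, but isomer narrowly leads". We part at dusk.

Dawn gives target at 57.3%; dusk gives target at 55.0%, with isomer at 34.6%.

    starting material + partner → isomer of the product (k = 19.0 L mol⁻¹ s⁻¹)
    starting material ⇌ tautomer (K = 5.30, k = 0.300 s⁻¹)
    starting material ⇌ dormant form (K = 4.00, k = 0.0600 s⁻¹)
    tautomer → decomposed reagent (k = 0.0710 s⁻¹)
    starting material + target → side product (k = 4.90 L mol⁻¹ s⁻¹)
    partner + tautomer → target (k = 81.0 L mol⁻¹ s⁻¹)

Dusk's isomer per target is 0.630 against my 0.760. For a flask like dawn charged with 5.20 equiv of partner, the slope gives 2.09, and that flask stores 1.62: isomer 60.0%, target 37.0%. Dusk is near rest at 3.00 min: by 30.0 min its dormant form falls from 1.21% to 0%, target gains 0.73 percentage points and isomer 0.34 points. Dawn's target gains 0.92 points over the same stretch, reaching 58.3%.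

(Readings and results stem from a simulated flask for an exercise, and the scatter is random.)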